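**Plan**
- Retrosynthesis: the three esters and the C7 carbinol are adjusted last. Rings A and B are then cut together through C8–C9 and C5–C10 (intramolecular Diels–Alder). In ring B, the C7 oxygen beside the exocyclic C8=C17 methylene is the trace of a 1-methoxy vinylallene diene (C17=C8=C7(OMe)–C6=C5). The oxygenated C20 on quaternary C10, trans to the C9 side chain, is the trace of an (E)-2-alkyl enal (C20HO–C10=C9).
- The open-chain precursor is cut at C6–C7 (Negishi coupling with methoxyallene), C5=C6 (Takai olefination), C9=C10 (aldol condensation of a γ-lactone with a linalool-derived aldehyde) and C3–C4 (reverse prenylation).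
- Forward: a C20–C10–C1–C2–C3 lactone is extended by C4/C5, C6, C9–C16 and finally C7/C8/C17. Rings A and B then form in one thermal step, followed by ester installation and the C7 alcohol.
- Stereochemistry: C13 from (R)-linalool; C2 from (R)-5-(hydroxymethyl)butyrolactone; C3 by Felkin–Anh prenylation; C5, C9 and C10 in the cycloaddition (alkene geometries, endo formyl, equatorial C2 silyloxy group); C7 by Corey–Bakshi–Shibata reduction.

Key step: step 13

Remark: carbon numbers are those of the labdane skeleton of the target (decalin C1–C10, side chain C11–C16, methylene C17, angular C20). β is the face of C20, so the target has 5α-H, a 9α (axial) side chain with 9β-H, 2α-angeloyloxy, 3α-acetoxy, 7α-OH and 13R.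

Step 1
Reactants: 1 (R)-(−)-linalool
Product: 2 (R)-linalool triethylsilyl ether
Conditions: Et3SiOTf, 2,6-lutidine, CH2Cl2, −78 → 0 °C
Reagents that add atoms: triethylsilyl trifluoromethanesulfonate, CC[Si](CC)(CC)OS(=O)(=O)C(F)(F)F
Why: Silyl triflate with a hindered base silylates the tertiary allylic alcohol without ionising it, and the ether later prevents lactol formation and oxa-Michael addition; no stereocentre is touched.

Step 2
Reactants: 2 (R)-linalool triethylsilyl ether
Product: 4 (4R)-4-methyl-4-(triethylsilyloxy)hex-5-enal, via secondary ozonide 3 (not isolated)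
Conditions: O3 (1.0 equiv, Sudan Red 7B end point), CH2Cl2, −78 °C; then PPh3, −78 °C → rt
Reagents that add atoms: ozone, [O-][O+]=O
Why: Chemoselective ozonolysis, since the electron-rich trisubstituted 6,7-alkene should react far faster than the monosubstituted vinyl group beside the silyloxy carbon, and phosphine reduction of the ozonide releases the aldehyde.

Step 3
Reactants: 5 (R)-5-(hydroxymethyl)dihydrofuran-2(3H)-one
Product: 6 (R)-5-oxotetrahydrofuran-2-carbaldehyde
Conditions: 2,2,6,6-tetramethylpiperidin-1-oxyl (10 mol %), PhI(OAc)2, CH2Cl2, rt; used crude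
Reagents that add atoms: none
Why: Oxoammonium-mediated oxidation stops at the aldehyde under anhydrous conditions and should not epimerise the α-oxygenated centre (future C2).

Step 4
Reactants: 6 (R)-5-oxotetrahydrofuran-2-carbaldehyde
Product: 7 (5R)-5-[(1S)-1-hydroxy-2,2-dimethylbut-3-en-1-yl]dihydrofuran-2(3H)-one
Conditions: prenyl bromide, Zn dust, THF/sat. aq. NH4Cl, 0 °C → rt
Reagents that add atoms: prenyl bromide (1-bromo-3-methylbut-2-ene), CC(C)=CCBr
Why: Barbier reverse prenylation, in which the allylzinc adds through its γ-carbon in a chair transition state to create the C4 gem-dimethyl carbon, and polar Felkin–Anh attack anti to the ring C–O bond should set C3 anti (erythro) to C2.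

Step 5
Reactants: 7 (5R)-5-[(1S)-1-hydroxy-2,2-dimethylbut-3-en-1-yl]dihydrofuran-2(3H)-one
Product: 8 (5R)-5-[(1S)-2,2-dimethyl-1-(triethylsilyloxy)but-3-en-1-yl]dihydrofuran-2(3H)-one
Conditions: Et3SiOTf, 2,6-lutidine, CH2Cl2, −78 → 0 °C
Reagents that add atoms: triethylsilyl trifluoromethanesulfonate, CC[Si](CC)(CC)OS(=O)(=O)C(F)(F)F
Why: Standard silylation, which protects C3–OH against retro-aldol cleavage once C5 becomes an aldehyde and against oxa-Michael addition later.

Step 6
Reactants: 8 (5R)-5-[(1S)-2,2-dimethyl-1-(triethylsilyloxy)but-3-en-1-yl]dihydrofuran-2(3H)-one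
Product: 10 (3S)-2,2-dimethyl-3-[(2R)-5-oxotetrahydrofuran-2-yl]-3-(triethylsilyloxy)propanal, via secondary ozonide 9 (not isolated)
Conditions: O3, CH2Cl2, −78 °C; then PPh3, −78 °C → rt
Reagents that add atoms: ozone, [O-][O+]=O
Why: Ozonolysis of the only alkene gives the non-enolisable C5 aldehyde (quaternary α-carbon), while the lactone and silyl ether are inert.

Step 7
Reactants: 10 (3S)-2,2-dimethyl-3-[(2R)-5-oxotetrahydrofuran-2-yl]-3-(triethylsilyloxy)propanal
Product: 11 (5R)-5-[(1S,3E)-4-iodo-2,2-dimethyl-1-(triethylsilyloxy)but-3-en-1-yl]dihydrofuran-2(3H)-one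
Conditions: CrCl2 (divalent chromium, 6 equiv), CHI3, THF/1,4-dioxane, 0 °C → rt
Reagents that add atoms: iodoform, IC(I)I
Why: Takai olefination, in which the geminal dichromium species from iodoform adds to the hindered aldehyde and eliminates to the (E)-alkenyl iodide (C6), and divalent chromium tolerates the lactone.

Step 8
Reactants: 11 (5R)-5-[(1S,3E)-4-iodo-2,2-dimethyl-1-(triethylsilyloxy)but-3-en-1-yl]dihydrofuran-2(3H)-one; 4 (4R)-4-methyl-4-(triethylsilyloxy)hex-5-enal
Product: 15 (3E,5R)-5-[(1S,3E)-4-iodo-2,2-dimethyl-1-(triethylsilyloxy)but-3-en-1-yl]-3-[(4R)-4-methyl-4-(triethylsilyloxy)hex-5-en-1-ylidene]dihydrofuran-2(3H)-one, via lithium enolate 12 (not isolated), via lithium aldolate 13 (not isolated), via aldol mesylate 14 (not isolated)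
Conditions: LiN(SiMe3)2, THF, −78 °C; then 4; then MsCl, −78 → 0 °C; then DBU, rt
Reagents that add atoms: none
Why: Aldol condensation, in which the lactone enolate adds to 4 and E1cB elimination of the mesylate should converge both aldol diastereomers on the more stable (E)-alkylidene lactone, fixing C11 cis to C1 and trans to C20.

Step 9
Reactants: 15 (E)-alkylidene lactone
Product: 16 (2E,4R,5S,7E)-4-hydroxy-8-iodo-N-methoxy-N,6,6-trimethyl-2-[(4R)-4-methyl-4-(triethylsilyloxy)hex-5-en-1-ylidene]-5-(triethylsilyloxy)oct-7-enamide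
Conditions: MeNH(OMe)·HCl, AlMe3, CH2Cl2, 0 °C → rt; used crude
Reagents that add atoms: N,O-dimethylhydroxylamine hydrochloride, CNOC.Cl
Why: Aluminium amide aminolysis of the lactone (Weinreb amide formation) frees C2–OH and leaves C20 at a level reducible to the aldehyde, without touching the C9=C10 geometry.

Step 10
Reactants: 16 hydroxy Weinreb amide
Product: 17 (2E,4R,5S,7E)-8-iodo-N-methoxy-N,6,6-trimethyl-2-[(4R)-4-methyl-4-(triethylsilyloxy)hex-5-en-1-ylidene]-4,5-bis(triethylsilyloxy)oct-7-enamide
Conditions: Et3SiOTf, 2,6-lutidine, CH2Cl2, −78 °C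
Reagents that add atoms: triethylsilyl trifluoromethanesulfonate, CC[Si](CC)(CC)OS(=O)(=O)C(F)(F)F
Why: Silylation of the freed C2 hydroxyl prevents relactonisation and later lactol formation with the enal, and any earlier 1,2-silyl shift between O2 and O3 is harmless because both end as triethylsilyl ethers.

Step 11
Reactants: 17 tris(triethylsilyl) alkenyl iodide Weinreb amide
Product: 18 (2E,4R,5S,7E)-N,9-dimethoxy-N,6,6-trimethyl-2-[(4R)-4-methyl-4-(triethylsilyloxy)hex-5-en-1-ylidene]-4,5-bis(triethylsilyloxy)undeca-7,9,10-trienamide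
Conditions: methoxyallene, n-BuLi, THF, −78 → −40 °C; ZnCl2; then 17, Pd(PPh3)4 (zerovalent palladium, 5 mol %), THF, 0 °C → rt
Reagents that add atoms: methoxyallene (1-methoxypropa-1,2-diene), COC=C=C
Why: Negishi coupling, in which the 1-methoxyallenylzinc reagent should couple at its oxygen-bearing carbon with the (E)-alkenyl iodide with retention of alkene geometry to install C7, C8 and C17, and organozinc reagents leave the Weinreb amide alone.

Step 12
Reactants: 18 methoxy vinylallene Weinreb amide
Product: 19 (2E,4R,5S,7E)-9-methoxy-6,6-dimethyl-2-[(4R)-4-methyl-4-(triethylsilyloxy)hex-5-en-1-ylidene]-4,5-bis(triethylsilyloxy)undeca-7,9,10-trienal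
Conditions: i-Bu2AlH, THF, −78 °C; aq. KNaC4H4O6 (potassium sodium tartrate) work-up at 0 °C; taken on at once
Reagents that add atoms: none
Why: Reduction of the Weinreb amide stops at the chelated tetrahedral intermediate, so the (E)-enal is released only on neutral work-up, which spares the acid-labile methoxyallene.

Step 13
Reactants: 19 open-chain (E)-enal with methoxy vinylallene
Product: 20 7-methoxy-2α,3α,13-tris(triethylsilyloxy)-9βH-labda-6,8(17),14-trien-20-al (trans-decalin, 5α-H, side chain 9α, 13R)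
Conditions: toluene (0.01 M), 2,6-di-tert-butyl-4-methylphenol (cat.), 25 → 70 °C
Reagents that add atoms: none
Why: Thermal, concerted but asynchronous normal-demand [4+2] cycloaddition: the HOMO of the 2-methoxy diene C5=C6–C7(OMe)=C8 (nucleophilic terminus C8, the central allene carbon) meets the LUMO of the (E)-2-alkyl enal C10=C9, so the C8–C9 bond leads and the C5–C10 bond follows in the same transition state, leaving C8=C17 as the exocyclic methylene and C6=C7 as a methyl enol ether. The closest known reaction types are the intramolecular Diels–Alder reaction of vinylallenes and the Diels–Alder reaction of 2-oxy-substituted vinylallenes with electron-poor alkenes. Ring B closes as the new cyclohexene of the [4+2] (bonds C8–C9 and C5–C10), and ring A closes at the same time as a six-membered carbocycle through the four-atom tether C1–C4 in a chair-like anti (trans-fused) array, helped by the C4 gem-dimethyl group. C9 and C10 follow from the (E)-enal by suprafacial addition (C11 trans to C20), C5 should be set trans to C20 by the (E)-C5=C6 alkene together with the endo formyl/exo tether arrangement, and the face is fixed by C2, whose silyloxy group must sit equatorial because on the other face it would be 1,3-diaxial to both the axial C4 methyl and the formyl group, while the axial C3 silyloxy group meets only hydrogens. The step needs periselectivity ([4+2] through carbon, not hetero-Diels–Alder through the formyl oxygen, and no [2+2]) and regioselectivity; these are secured by the tether, which can span only C5/C10, by the matched polarisation (OMe at C7 para to the formyl at C10), and by quaternary C4, which offers no hydrogen for the 1,5-shift that otherwise drains vinylallenes.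

Step 14
Reactants: 20 tris(triethylsilyl) cycloadduct
Product: 21 2α,3α,13-trihydroxy-7-methoxy-9βH-labda-6,8(17),14-trien-20-al
Conditions: Bu4NF, AcOH (1:1, excess), THF, 0 °C → rt
Reagents that add atoms: none
Why: Buffered fluoride cleaves all three Si–O bonds under near-neutral conditions, which the acid-labile 2-methoxydiene and the non-enolisable angular aldehyde should survive.

Step 15
Reactants: 21 triol aldehyde
Product: 22 2α-angeloyloxy-3α,13-dihydroxy-7-methoxy-9βH-labda-6,8(17),14-trien-20-al
Conditions: angelic acid, 2,4,6-trichlorobenzoyl chloride, Et3N, toluene, rt; then 21, 75 °C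
Reagents that add atoms: angelic acid [(Z)-2-methylbut-2-enoic acid], C/C=C(/C)C(=O)O
Why: Yamaguchi-type mixed-anhydride esterification without a nucleophilic amine catalyst (which would isomerise Z to E) should acylate the equatorial C2–OH in preference to the axial, neopentyl C3–OH and the tertiary C13–OH, and keeping C20 as the aldehyde removes the primary alcohol as a competitor.

Step 16
Reactants: 22 C2 angelate aldehyde
Product: 23 2α-angeloyloxy-7-methoxy-9βH-labda-6,8(17),14-triene-3α,13,20-triol
Conditions: NaBH4, THF/MeOH, 0 °C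
Reagents that add atoms: none
Why: Borohydride reduces only the aldehyde, since the hindered conjugated angelate and the enol ether are inert at 0 °C.

Step 17
Reactants: 23 triol angelate
Product: 24 3α,20-diacetoxy-2α-angeloyloxy-7-methoxy-9βH-labda-6,8(17),14-trien-13-ol
Conditions: Ac2O, pyridine, rt → 40 °C (no 4-dimethylaminopyridine)
Reagents that add atoms: acetic anhydride, CC(=O)OC(C)=O
Why: Acetic anhydride in pyridine acetylates the primary C20–OH and the axial secondary C3–OH but should leave the tertiary allylic C13–OH untouched in the absence of an acyl-transfer catalyst, and the buffered medium preserves the enol ether.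

Step 18
Reactants: 24 diacetate angelate enol ether
Product: 25 3α,20-diacetoxy-2α-angeloyloxy-13-hydroxy-9βH-labda-8(17),14-dien-7-one
Conditions: oxalic acid (0.1 M aq.), THF, 0 °C → rt; used promptly
Reagents that add atoms: water, O
Why: Enol ether hydrolysis, in which protonation at C6 gives a C7 oxocarbenium ion that water converts into the ketone, unveiling the 8(17)-en-7-one while dilute acid in the cold spares the tertiary allylic alcohol and the esters.

Step 19
Reactants: 25 exo-methylene enone
Product: 26 CNP0147212.1, 3α,20-diacetoxy-2α-angeloyloxy-9βH-labda-8(17),14-diene-7α,13-diol (13R)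
Conditions: (S)-1-methyl-3,3-diphenyltetrahydro-1H,3H-pyrrolo[1,2-c][1,3,2]oxazaborole (20 mol %), catecholborane, toluene, −78 → −40 °C
Reagents that add atoms: none
Why: Corey–Bakshi–Shibata reduction, in which the (S)-oxazaborolidine should treat the alkenyl (C8) side as the large group and deliver hydride 1,2 to the β-face to give the 7R (7α, axial) alcohol, the same sense favoured by the axial C9 side chain that blocks the α-face trajectory; esters are not reduced.

**Compound list**
1 | (R)-(−)-linalool, (3R)-3,7-dimethylocta-1,6-dien-3-ol | C=C[C@](C)(O)CCC=C(C)C | starting material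
2 | (R)-linalool triethylsilyl ether | C=C[C@](C)(O[Si](CC)(CC)CC)CCC=C(C)C | intermediate
3 | secondary ozonide of 2 at the 6,7-alkene (1,2,4-trioxolane, both epimers at the acetal CH) | C=C[C@](C)(O[Si](CC)(CC)CC)CCC1OOC(C)(C)O1 | intermediate (not isolated)
4 | (4R)-4-methyl-4-(triethylsilyloxy)hex-5-enal | C=C[C@](C)(O[Si](CC)(CC)CC)CCC=O | intermediate
5 | (R)-5-(hydroxymethyl)dihydrofuran-2(3H)-one | OC[C@H]1CCC(=O)O1 | starting material
6 | (R)-5-oxotetrahydrofuran-2-carbaldehyde | O=C[C@H]1CCC(=O)O1 | intermediate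
7 | (5R)-5-[(1S)-1-hydroxy-2,2-dimethylbut-3-en-1-yl]dihydrofuran-2(3H)-one | C=CC(C)(C)[C@H](O)[C@H]1CCC(=O)O1 | intermediate
8 | (5R)-5-[(1S)-2,2-dimethyl-1-(triethylsilyloxy)but-3-en-1-yl]dihydrofuran-2(3H)-one | C=CC(C)(C)[C@H](O[Si](CC)(CC)CC)[C@H]1CCC(=O)O1 | intermediate
9 | secondary ozonide of 8 (3-substituted 1,2,4-trioxolane, both epimers) | CC(C)(C1OCOO1)[C@H](O[Si](CC)(CC)CC)[C@H]2CCC(=O)O2 | intermediate (not isolated)
10 | (3S)-2,2-dimethyl-3-[(2R)-5-oxotetrahydrofuran-2-yl]-3-(triethylsilyloxy)propanal | O=CC(C)(C)[C@H](O[Si](CC)(CC)CC)[C@H]1CCC(=O)O1 | intermediate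
11 | (5R)-5-[(1S,3E)-4-iodo-2,2-dimethyl-1-(triethylsilyloxy)but-3-en-1-yl]dihydrofuran-2(3H)-one | I/C=C/C(C)(C)[C@H](O[Si](CC)(CC)CC)[C@H]1CCC(=O)O1 | intermediate
12 | lithium enolate of lactone 11 | I/C=C/C(C)(C)[C@H](O[Si](CC)(CC)CC)[C@H]1CC=C([O-])O1.[Li+] | intermediate (not isolated)
13 | lithium aldolate from 12 and 4 (diastereomers at the two new centres) | [Li+].[O-]C(CC[C@@](C)(O[Si](CC)(CC)CC)C=C)C1C[C@H]([C@@H](O[Si](CC)(CC)CC)C(C)(C)/C=C/I)OC1=O | intermediate (not isolated)
14 | methanesulfonate of aldol 13 (diastereomers at the two new centres) | CS(=O)(=O)OC(CC[C@@](C)(O[Si](CC)(CC)CC)C=C)C1C[C@H]([C@@H](O[Si](CC)(CC)CC)C(C)(C)/C=C/I)OC1=O | intermediate (not isolated)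
15 | (3E,5R)-5-[(1S,3E)-4-iodo-2,2-dimethyl-1-(triethylsilyloxy)but-3-en-1-yl]-3-[(4R)-4-methyl-4-(triethylsilyloxy)hex-5-en-1-ylidene]dihydrofuran-2(3H)-one | O=C1O[C@@H]([C@@H](O[Si](CC)(CC)CC)C(C)(C)/C=C/I)C/C1=C\CC[C@@](C)(O[Si](CC)(CC)CC)C=C | intermediate
16 | (2E,4R,5S,7E)-4-hydroxy-8-iodo-N-methoxy-N,6,6-trimethyl-2-[(4R)-4-methyl-4-(triethylsilyloxy)hex-5-en-1-ylidene]-5-(triethylsilyloxy)oct-7-enamide | CON(C)C(=O)/C(C[C@@H](O)[C@@H](O[Si](CC)(CC)CC)C(C)(C)/C=C/I)=C/CC[C@@](C)(O[Si](CC)(CC)CC)C=C | intermediate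
17 | (2E,4R,5S,7E)-8-iodo-N-methoxy-N,6,6-trimethyl-2-[(4R)-4-methyl-4-(triethylsilyloxy)hex-5-en-1-ylidene]-4,5-bis(triethylsilyloxy)oct-7-enamide | CON(C)C(=O)/C(C[C@@H](O[Si](CC)(CC)CC)[C@@H](O[Si](CC)(CC)CC)C(C)(C)/C=C/I)=C/CC[C@@](C)(O[Si](CC)(CC)CC)C=C | intermediate
18 | (2E,4R,5S,7E)-N,9-dimethoxy-N,6,6-trimethyl-2-[(4R)-4-methyl-4-(triethylsilyloxy)hex-5-en-1-ylidene]-4,5-bis(triethylsilyloxy)undeca-7,9,10-trienamide | CON(C)C(=O)/C(C[C@@H](O[Si](CC)(CC)CC)[C@@H](O[Si](CC)(CC)CC)C(C)(C)/C=C/C(OC)=C=C)=C/CC[C@@](C)(O[Si](CC)(CC)CC)C=C | intermediate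
19 | (2E,4R,5S,7E)-9-methoxy-6,6-dimethyl-2-[(4R)-4-methyl-4-(triethylsilyloxy)hex-5-en-1-ylidene]-4,5-bis(triethylsilyloxy)undeca-7,9,10-trienal | O=C/C(C[C@@H](O[Si](CC)(CC)CC)[C@@H](O[Si](CC)(CC)CC)C(C)(C)/C=C/C(OC)=C=C)=C/CC[C@@](C)(O[Si](CC)(CC)CC)C=C | intermediate
20 | 7-methoxy-2α,3α,13-tris(triethylsilyloxy)-9βH-labda-6,8(17),14-trien-20-al (5α-H, 9α side chain, 13R) | C=C[C@](C)(O[Si](CC)(CC)CC)CC[C@@H]1C(=C)C(OC)=C[C@H]2C(C)(C)[C@H](O[Si](CC)(CC)CC)[C@H](O[Si](CC)(CC)CC)C[C@]12C=O | intermediate
21 | 2α,3α,13-trihydroxy-7-methoxy-9βH-labda-6,8(17),14-trien-20-al | C=C[C@](C)(O)CC[C@@H]1C(=C)C(OC)=C[C@H]2C(C)(C)[C@H](O)[C@H](O)C[C@]12C=O | intermediate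
22 | 2α-angeloyloxy-3α,13-dihydroxy-7-methoxy-9βH-labda-6,8(17),14-trien-20-al | C=C[C@](C)(O)CC[C@@H]1C(=C)C(OC)=C[C@H]2C(C)(C)[C@H](O)[C@H](OC(=O)/C(C)=C\C)C[C@]12C=O | intermediate
23 | 2α-angeloyloxy-7-methoxy-9βH-labda-6,8(17),14-triene-3α,13,20-triol | C=C[C@](C)(O)CC[C@@H]1C(=C)C(OC)=C[C@H]2C(C)(C)[C@H](O)[C@H](OC(=O)/C(C)=C\C)C[C@]12CO | intermediate
24 | 3α,20-diacetoxy-2α-angeloyloxy-7-methoxy-9βH-labda-6,8(17),14-trien-13-ol | C=C[C@](C)(O)CC[C@@H]1C(=C)C(OC)=C[C@H]2C(C)(C)[C@H](OC(C)=O)[C@H](OC(=O)/C(C)=C\C)C[C@]12COC(C)=O | intermediate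
25 | 3α,20-diacetoxy-2α-angeloyloxy-13-hydroxy-9βH-labda-8(17),14-dien-7-one | C=C[C@](C)(O)CC[C@@H]1C(=C)C(=O)C[C@H]2C(C)(C)[C@H](OC(C)=O)[C@H](OC(=O)/C(C)=C\C)C[C@]12COC(C)=O | intermediate
26 | CNP0147212.1, 3α,20-diacetoxy-2α-angeloyloxy-9βH-labda-8(17),14-diene-7α,13-diol (13R) | C=C[C@](C)(O)CC[C@@H]1C(=C)[C@H](O)C[C@H]2C(C)(C)[C@H](OC(C)=O)[C@H](OC(=O)/C(C)=C\C)C[C@]12COC(C)=O | target

**Count**
Total steps: 19. Longest linear sequence: 17 (steps 3–19, from 5); steps 1–2 form the side branch that joins in step 8.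

**Steps most likely to fail**

Step 13. The formyl group may engage the electron-rich allenyl enol ether as an oxadiene (hetero-Diels–Alder), or the endo and facial preferences may erode in the uncatalysed reaction. The fallback changes the dienophile activator to a nitrile, which is linear, cannot act as a heterodiene and can be purified before cyclisation. It sets out from enal 19, condensed in the cold as soon as it is liberated. NH2OH·HCl/pyridine in EtOH at 0 °C should give the (E)-aldoxime F1. 1,1'-Carbonyldiimidazole in CH2Cl2 should dehydrate it to the (2E)-alkylidene nitrile F2. Heating in toluene at 110 °C should give the angular nitrile cycloadduct F3 by the same [4+2] reaction, with the tether alone directing trans-fusion and face. i-Bu2AlH (CH2Cl2, −78 °C) followed by buffered hydrolysis of the aldimine comes back to the route at aldehyde 20.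

Step 11. Coupling may pass through the propargyl isomer of the organometallic, or the alkoxyallenylzinc may decompose faster than it couples with the alkenyl iodide next to quaternary C4. The fallback forms the C6–C7 bond by carbonyl addition and creates the allene by isomerisation. It sets out from iodide 17. Nozaki–Hiyama–Kishi coupling with 3-(trimethylsilyl)propynal [CrCl2 (divalent chromium), NiCl2 (cat.), DMF] should give the dienyl propargyl carbinol F4 as both C7 epimers, a centre that later becomes sp2. O-Methylation (MeOTf, 2,6-di-tert-butyl-4-methylpyridine, CH2Cl2) gives the methyl ether F5. K2CO3 in MeOH removes the alkynyl silyl group to give the terminal alkyne F6. Catalytic KOtBu in THF then moves the doubly activated C7 hydrogen to the alkyne terminus (propargyl-to-allenyl ether isomerisation) and comes back to the route at 18.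

Step 19. Hydride may be delivered along the axial trajectory to the α-face, giving the equatorial 7β-alcohol. The fallback sets C7 by SN2 inversion instead of by face-selective reduction. It sets out from enone 25. Luche reduction (NaBH4, CeCl3·7H2O, MeOH, −78 °C) gives the 7β-alcohol F7. Mitsunobu reaction with chloroacetic acid (PPh3, diisopropyl azodicarboxylate, toluene) inverts C7 to the 7α-chloroacetate F8, the tertiary C13–OH being inert. Thiourea/NaHCO3 in EtOH cleaves the chloroacetate in the presence of the acetates and the angelate and comes back to the route at 26.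

**Further compounds**
F1 | step 13 | (E)-aldoxime of enal 19 | O/N=C/C(C[C@@H](O[Si](CC)(CC)CC)[C@@H](O[Si](CC)(CC)CC)C(C)(C)/C=C/C(OC)=C=C)=C/CC[C@@](C)(O[Si](CC)(CC)CC)C=C
F2 | step 13 | (2E,4R,5S,7E)-9-methoxy-6,6-dimethyl-2-[(4R)-4-methyl-4-(triethylsilyloxy)hex-5-en-1-ylidene]-4,5-bis(triethylsilyloxy)undeca-7,9,10-trienenitrile | N#C/C(C[C@@H](O[Si](CC)(CC)CC)[C@@H](O[Si](CC)(CC)CC)C(C)(C)/C=C/C(OC)=C=C)=C/CC[C@@](C)(O[Si](CC)(CC)CC)C=C
F3 | step 13 | 7-methoxy-2α,3α,13-tris(triethylsilyloxy)-9βH-labda-6,8(17),14-triene-20-nitrile | C=C[C@](C)(O[Si](CC)(CC)CC)CC[C@@H]1C(=C)C(OC)=C[C@H]2C(C)(C)[C@H](O[Si](CC)(CC)CC)[C@H](O[Si](CC)(CC)CC)C[C@]12C#N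
F4 | step 11 | dienyl propargyl carbinol from 17 and 3-(trimethylsilyl)propynal (both C7 epimers) | CON(C)C(=O)/C(C[C@@H](O[Si](CC)(CC)CC)[C@@H](O[Si](CC)(CC)CC)C(C)(C)/C=C/C(O)C#C[Si](C)(C)C)=C/CC[C@@](C)(O[Si](CC)(CC)CC)C=C
F5 | step 11 | C7 methyl ether of F4 | CON(C)C(=O)/C(C[C@@H](O[Si](CC)(CC)CC)[C@@H](O[Si](CC)(CC)CC)C(C)(C)/C=C/C(OC)C#C[Si](C)(C)C)=C/CC[C@@](C)(O[Si](CC)(CC)CC)C=C
F6 | step 11 | terminal alkyne from F5 | CON(C)C(=O)/C(C[C@@H](O[Si](CC)(CC)CC)[C@@H](O[Si](CC)(CC)CC)C(C)(C)/C=C/C(OC)C#C)=C/CC[C@@](C)(O[Si](CC)(CC)CC)C=C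
F7 | step 19 | 7β-alcohol (7-epimer of 26) | C=C[C@](C)(O)CC[C@@H]1C(=C)[C@@H](O)C[C@H]2C(C)(C)[C@H](OC(C)=O)[C@H](OC(=O)/C(C)=C\C)C[C@]12COC(C)=O
F8 | step 19 | 7α-chloroacetate of 26 | C=C[C@](C)(O)CC[C@@H]1C(=C)[C@H](OC(=O)CCl)C[C@H]2C(C)(C)[C@H](OC(C)=O)[C@H](OC(=O)/C(C)=C\C)C[C@]12COC(C)=O
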